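**Retrosynthetic overview**

1. Numbering follows the target SMILES (C1 to C28). Ring A = piperidine (N24, C23, C22, C7, C10, C26); ring B = seven-membered carbocycle (C7, C10, C11, C12, C13, C14, C22); ring C = ester-bearing cyclopentene (C14, C15, C16, C21, C22); ring D = cyclopentene (C13, C14, C15, C27, C28); hemiketal ring = C3, C5, C6, C7, C8, O9.
2. The route rests on the C11–C12 single bond of ring B. C12 is allylic to the dienoate C13=C14–C15=C16–CO2Me, so this bond is made last by cutting NH out of the azocane C10–C11–NH–C12–C13 (isodiazene, loss of N2, collapse of the C11/C12 radical pair), which contracts the eight-membered ring to ring B.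
3. Azocane: intramolecular reductive amination of a C11 aldehyde (from a vinyl group on C10) with a C12 amine (aminomethyl cross-coupling at C13 of a dienyl triflate). Ring D: carbonylative Stille coupling and Nazarov cyclisation on the ring C enol triflate. Ring C: rhodium-catalysed hydroacylation of the C14 aldehyde onto a 2-(methoxycarbonyl)allyl arm on C22.
4. C10 and quaternary C7: vinyl conjugate addition and Mukaiyama–Michael addition to ethyl vinyl ketone on an unsaturated γ-lactone (C7–C8(=O)–O–C14–C22) that differentiates both faces; the hemiketal ring is carried as its methyl ketal. Quaternary C22: enantioselective alkylation of the piperidone β-keto ester.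
5. Order of ring formation: ring A (bought) → temporary γ-lactone → hemiketal ring (as methyl ketal) → ring C → ring D → azocane → ring B.

Key step: step 19

Assumption: the facial sense of the phase-transfer catalyst in step 1 cannot be predicted with confidence, so the catalyst antipode that gives (3S)-3 is taken; C16 is carried as an epimeric mixture from 15 to 18 (it becomes sp2 in 19), and the methyl ketal at C3 is taken to be the thermodynamic anomer with axial methoxy.

**Route**

Step 1
Reactants: 1 methyl 1-methyl-4-oxopiperidine-3-carboxylate; 2 2,3-dibromopropene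
Product: 3 methyl (3S)-3-(2-bromoprop-2-en-1-yl)-1-methyl-4-oxopiperidine-3-carboxylate
Conditions: chiral N-spiro bis(binaphthyl)ammonium bromide phase-transfer catalyst (2 mol %), K2CO3, toluene, −20 °C
Reagents that add atoms: none
Why: Enantioselective phase-transfer alkylation of a cyclic β-keto ester, in which the chiral ammonium–enolate ion pair exposes one face of C22 to the allylic bromide and so sets the quaternary stereocentre C22, while C-alkylation of the enolate should outrun quaternisation of the tertiary amine.

Step 2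
Reactants: 3 methyl (3S)-3-(2-bromoprop-2-en-1-yl)-1-methyl-4-oxopiperidine-3-carboxylate
Product: 4 methyl (3S)-3-(2-bromoprop-2-en-1-yl)-1-methyl-4-(trifluoromethanesulfonyloxy)-1,2,3,6-tetrahydropyridine-3-carboxylate
Conditions: KN(SiMe3)2, PhNTf2, THF, −78 °C
Reagents that add atoms: N-phenylbis(trifluoromethanesulfonimide), O=S(=O)(N(c1ccccc1)S(=O)(=O)C(F)(F)F)C(F)(F)F
Why: Enol triflate formation, in which the ketone can enolise only towards C10 because C22 carries no hydrogen, so the C7=C10 double bond is fixed.

Step 3
Reactants: 4 enol triflate ester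
Product: 5 (3R)-3-(2-bromoprop-2-en-1-yl)-3-(hydroxymethyl)-1-methyl-1,2,3,6-tetrahydropyridin-4-yl trifluoromethanesulfonate
Conditions: i-Bu2AlH (3 equiv), CH2Cl2, −78 to −40 °C; Rochelle salt work-up
Reagents that add atoms: none
Why: Hydride reduction of the ester gives the neopentyl alcohol at C14, while the alkenyl triflate and the alkenyl bromide should not be attacked by the aluminium hydride at low temperature.

Step 4
Reactants: 5 hydroxymethyl enol triflate
Product: 6 (3aR)-3a-(2-bromoprop-2-en-1-yl)-5-methyl-3a,4,5,6-tetrahydrofuro[3,4-c]pyridin-1(3H)-one (unsaturated γ-lactone C7–C8(=O)–O–C14–C22 with C7=C10)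
Conditions: Pd(OAc)2 (5 mol %), Ph2P(CH2)3PPh2, CO (1 atm), i-Pr2NEt, DMF, 25–40 °C
Reagents that add atoms: carbon monoxide, [C-]#[O+]
Why: Palladium-catalysed carbonylative lactonisation, in which the alkenyl triflate adds to zerovalent palladium at room temperature, CO inserts and the C14 hydroxyl captures the acylpalladium in a five-membered closure that brings in C8, whereas the 1,1-disubstituted alkenyl bromide should react only on heating.

Step 5
Reactants: 6 unsaturated γ-lactone; 7 ethyl vinyl ketone
Product: 9 keto lactone (3aR,7S,7aR)-3a-(2-bromoprop-2-en-1-yl)-7-ethenyl-5-methyl-7a-(3-oxopentyl)hexahydrofuro[3,4-c]pyridin-1(3H)-one, via silyl ketene acetal 8 (not isolated)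
Conditions: CH2=CHMgBr, CuBr·SMe2 (20 mol %), Me3SiCl, THF, −78 °C; then 7, TiCl4 (2.2 equiv), CH2Cl2, −78 °C
Reagents that add atoms: vinylmagnesium bromide, C=C[Mg]Br
Why: Copper-catalysed conjugate addition followed by Mukaiyama–Michael addition, in which the lactone holds C14 in the enoate plane so that the C21 arm on C22 is pseudoaxial and vinyl enters C10 from the other face (sets C10), and the ketene acetal then adds to the enone through C7 anti to the vinyl group with the lactone staying cis-fused (sets quaternary C7 with C6 cis to C21).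

Step 6
Reactants: 9 keto lactone
Product: 10 (3aR,7S,7aR)-3a-(2-bromoprop-2-en-1-yl)-7a-(3,3-dimethoxypentyl)-7-ethenyl-5-methylhexahydrofuro[3,4-c]pyridin-1(3H)-one
Conditions: HC(OMe)3, MeOH, TsOH·H2O (1.2 equiv), 25 °C; NaHCO3
Reagents that add atoms: trimethyl orthoformate, COC(OC)OC
Why: Acid-catalysed ketalisation with an orthoester protects the C3 ketone, the only ketone present, so that the lactone can be reduced in the next step.

Step 7
Reactants: 10 dimethyl ketal lactone
Product: 11 [(3R,4R,5S)-3-(2-bromoprop-2-en-1-yl)-4-(3,3-dimethoxypentyl)-5-ethenyl-1-methylpiperidine-3,4-diyl]dimethanol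
Conditions: LiAlH4, THF, 0 °C
Reagents that add atoms: none
Why: Hydride reduction of the γ-lactone gives the C8/C14 diol, and the ketal, the alkenyl bromide and the vinyl group should be stable to LiAlH4 at 0 °C.

Step 8
Reactants: 11 diol dimethyl ketal
Product: 12 spiroketal alcohol (ring A with the 2-ethyl-2-methoxytetrahydropyran spiro at C7, vinyl on C10, CH2OH and 2-bromoallyl on C22)
Conditions: camphorsulfonic acid (1.2 equiv), CH2Cl2/MeOH 20:1, 25 °C; NaHCO3
Reagents that add atoms: none
Why: Intramolecular transketalisation, in which only the C8 hydroxyl can reach C3 through a six-membered ring (C14–OH would need a seven-membered ring), closes the hemiketal ring as its methyl ketal with the anomerically favoured axial methoxy group at C3 and leaves C14–OH free.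

Step 9
Reactants: 12 spiroketal alcohol
Product: 13 spiroketal aldehyde (C14 formyl on C22)
Conditions: SO3·pyridine, Me2SO, i-Pr2NEt, CH2Cl2, 0 °C
Reagents that add atoms: none
Why: Parikh–Doering oxidation turns the remaining primary alcohol into the non-enolisable α-quaternary aldehyde without touching the tertiary amine or the ketal.

Step 10
Reactants: 13 spiroketal aldehyde
Product: 14 acrylate aldehyde (C22 carries CHO and CH2C(=CH2)CO2Me)
Conditions: PdCl2(PPh3)2 (5 mol %), CO (3 bar), MeOH, Et3N, DMF, 60 °C
Reagents that add atoms: carbon monoxide, [C-]#[O+]; methanol, CO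
Why: Palladium-catalysed methoxycarbonylation of the alkenyl bromide gives the 2-substituted acrylate (C17 ester on C16), and the aldehyde should be inert to CO, methanol and triethylamine.

Step 11
Reactants: 14 acrylate aldehyde
Product: 15 spiro cyclopentanone (ring C with C14 ketone and CO2Me on C16; C16 epimers)
Conditions: [Rh(Ph2PCH2CH2PPh2)]ClO4 (5 mol %), CH2Cl2, 25 °C (14 as its HBF4 salt); NaHCO3
Reagents that add atoms: none
Why: Rhodium-catalysed intramolecular hydroacylation of a 2,2-disubstituted 4-pentenal, in which the aldehyde C–H adds to monovalent rhodium, the acrylate alkene inserts and reductive elimination closes ring C as the cyclopentanone; the new C16 centre is a mixture that is erased in step 15.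

Step 12
Reactants: 15 spiro cyclopentanone
Product: 16 ring C enol triflate (C14(OTf)=C15)
Conditions: KN(SiMe3)2 (1.05 equiv), PhNTf2, THF, −78 °C
Reagents that add atoms: N-phenylbis(trifluoromethanesulfonimide), O=S(=O)(N(c1ccccc1)S(=O)(=O)C(F)(F)F)C(F)(F)F
Why: Kinetic enol triflate formation, in which the ring C ketone can enolise only towards C15 because C22 is quaternary and the ketone α-hydrogens are more acidic than the ester α-hydrogen.

Step 13
Reactants: 16 ring C enol triflate
Product: 17 divinyl ketone (C14 carries C13(=O)CH=CH2)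
Conditions: Pd(PPh3)4 (5 mol %), LiCl, CO (3 bar), CH2=CHSnBu3, THF, 60 °C
Reagents that add atoms: carbon monoxide, [C-]#[O+]; tributyl(vinyl)stannane, CCCC[Sn](CCCC)(CCCC)C=C
Why: Carbonylative Stille coupling, in which CO inserts into the alkenylpalladium bond and vinyl is transferred from tin, gives the cross-conjugated divinyl ketone with C13 as the carbonyl carbon.

Step 14
Reactants: 17 divinyl ketone
Product: 18 bicyclic enone (rings C and D; C13 ketone, C14=C15, CO2Me on C16)
Conditions: MeSO3H (4 equiv), CH2Cl2, 0 to 25 °C; then MeOH; NaHCO3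
Reagents that add atoms: none
Why: Nazarov cyclisation, in which protonation gives the pentadienyl cation, conrotatory 4π closure forms C15–C27 (ring D) and proton loss places the double bond at the more substituted C14=C15 position, the methanol quench returning the hemiketal ring to its methyl ketal.

Step 15
Reactants: 18 bicyclic enone
Product: 19 dienyl triflate (TfO–C13=C14–C15=C16–CO2Me)
Conditions: NaH (1.1 equiv), PhNTf2, THF, 0 °C
Reagents that add atoms: N-phenylbis(trifluoromethanesulfonimide), O=S(=O)(N(c1ccccc1)S(=O)(=O)C(F)(F)F)C(F)(F)F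
Why: Deprotonation at C16, the vinylogous β-keto ester position, gives the extended enolate, and O-sulfonylation at the C13 oxygen delivers the fully conjugated dienyl triflate, which also removes the C16 stereocentre.

Step 16
Reactants: 19 dienyl triflate
Product: 20 Boc-aminomethyl diene (C12H2NHBoc on C13)
Conditions: Pd(OAc)2 (5 mol %), 2-dicyclohexylphosphino-2′,4′,6′-triisopropylbiphenyl (10 mol %), K2CO3, toluene/H2O 4:1, 85 °C
Reagents that add atoms: potassium [(tert-butoxycarbonylamino)methyl]trifluoroborate, CC(C)(C)OC(=O)NC[B-](F)(F)F.[K+]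
Why: Suzuki–Miyaura coupling of the alkenyl triflate with an aminomethyltrifluoroborate attaches C12 with its protected nitrogen to C13.

Step 17
Reactants: 20 Boc-aminomethyl diene
Product: 21 Boc-amino aldehyde (C11 formyl on C10)
Conditions: OsO4 (2 mol %), NaIO4 (4 equiv), 2,6-lutidine, dioxane/H2O 3:1, 25 °C
Reagents that add atoms: osmium tetroxide, O=[Os](=O)(=O)=O; sodium periodate, [Na+].[O-]I(=O)(=O)=O
Why: Lemieux–Johnson cleavage, in which OsO4 should dihydroxylate the unhindered monosubstituted vinyl group much faster than the tetrasubstituted, ester-deactivated diene and periodate cleaves the diol to the C11 aldehyde.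

Step 18
Reactants: 21 Boc-amino aldehyde
Product: 24 azocane (aza-homologue of the target with NH between C11 and C12), via amino aldehyde 22 (not isolated), via cyclic imine 23 (not isolated)
Conditions: CF3CO2H, CH2Cl2, H2O (5 equiv), 0 to 25 °C; evaporate; then i-Pr2NEt, NaBH(OAc)3, ClCH2CH2Cl (2 mM), 25 °C
Reagents that add atoms: water, O
Why: Acid removes the Boc group and hydrolyses the methyl ketal to the hemiketal, and intramolecular reductive amination then closes the eight-membered ring, since only the C10 epimer with C11 cis to C14 can cyclise and the aldehyde α-centre can correct itself through the enamine.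

Step 19
Reactants: 24 azocane
Product: 26 target compound, via isodiazene 25 (not isolated)
Conditions: N-(benzyloxy)-N-(pivaloyloxy)-4-(trifluoromethyl)benzamide (1.5 equiv), THF, 45 °C
Reagents that add atoms: none
Why: Nitrogen deletion through an isodiazene: the secondary amine attacks the amide nitrogen of the anomeric amide with loss of pivalate, the N-amino-N-alkoxyamide expels the benzyl ester to give isodiazene 25, and this loses N2 to a singlet pair made of the primary C11 radical and the C12 radical, which is delocalised over the dienoate. The closest known reactions are the nitrogen deletions of benzylic secondary amines with the same reagent, including ring contractions of cyclic amines. Ring B is closed by contraction of the azocane from eight to seven atoms through in-cage recombination of the tethered radical pair, which forms the C11–C12 σ bond. No stereocentre is formed and none is touched, because C10 only neighbours the C11 radical. The step needs bond formation at C12 and not at C14 or C16 of the delocalised radical: C12 is the carbon left next to C11 when N2 departs, bonding there keeps the dienoate conjugated, and bonding at C14 or C16 would build a quaternary carbon in a more strained ring. The tertiary amine N24 cannot form an isodiazene, and the tertiary hemiketal hydroxyl should not consume the reagent.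

**Compound list**

1 | methyl 1-methyl-4-oxopiperidine-3-carboxylate | CN1CCC(=O)C(C1)C(=O)OC | starting material
2 | 2,3-dibromopropene | BrCC(Br)=C | starting material
3 | methyl (3S)-3-(2-bromoprop-2-en-1-yl)-1-methyl-4-oxopiperidine-3-carboxylate | CN1CCC(=O)[C@@](C1)(CC(Br)=C)C(=O)OC | intermediate
4 | methyl (3S)-3-(2-bromoprop-2-en-1-yl)-1-methyl-4-(trifluoromethanesulfonyloxy)-1,2,3,6-tetrahydropyridine-3-carboxylate | CN1CC=C(OS(=O)(=O)C(F)(F)F)[C@@](C1)(CC(Br)=C)C(=O)OC | intermediate
5 | (3R)-3-(2-bromoprop-2-en-1-yl)-3-(hydroxymethyl)-1-methyl-1,2,3,6-tetrahydropyridin-4-yl trifluoromethanesulfonate | CN1CC=C(OS(=O)(=O)C(F)(F)F)[C@@](C1)(CC(Br)=C)CO | intermediate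
6 | (3aR)-3a-(2-bromoprop-2-en-1-yl)-5-methyl-3a,4,5,6-tetrahydrofuro[3,4-c]pyridin-1(3H)-one | CN1CC=C2C(=O)OC[C@]2(C1)CC(Br)=C | intermediate
7 | ethyl vinyl ketone (pent-1-en-3-one) | CCC(=O)C=C | starting material
8 | trimethylsilyl ketene acetal of the C10-vinyl lactone (C7=C8(OSiMe3)–O; vinyl on C10 trans to the 2-bromoallyl arm) | CN1C[C@@H](C=C)C2=C(O[Si](C)(C)C)OC[C@]2(C1)CC(Br)=C | intermediate (not isolated)
9 | (3aR,7S,7aR)-3a-(2-bromoprop-2-en-1-yl)-7-ethenyl-5-methyl-7a-(3-oxopentyl)hexahydrofuro[3,4-c]pyridin-1(3H)-one | CCC(=O)CC[C@]12C(=O)OC[C@@]1(CC(Br)=C)CN(C)C[C@H]2C=C | intermediate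
10 | (3aR,7S,7aR)-3a-(2-bromoprop-2-en-1-yl)-7a-(3,3-dimethoxypentyl)-7-ethenyl-5-methylhexahydrofuro[3,4-c]pyridin-1(3H)-one | CCC(OC)(OC)CC[C@]12C(=O)OC[C@@]1(CC(Br)=C)CN(C)C[C@H]2C=C | intermediate
11 | [(3R,4R,5S)-3-(2-bromoprop-2-en-1-yl)-4-(3,3-dimethoxypentyl)-5-ethenyl-1-methylpiperidine-3,4-diyl]dimethanol | CCC(OC)(OC)CC[C@@]1(CO)[C@H](C=C)CN(C)C[C@@]1(CO)CC(Br)=C | intermediate
12 | spiroketal alcohol: N-methylpiperidine with the (R)-2-ethyl-2-methoxytetrahydropyran spiro at C7, vinyl on C10, CH2OH and 2-bromoallyl on C22 (C7, C10, C22 arranged as in the target) | CC[C@]1(OC)CC[C@@]2(CO1)[C@H](C=C)CN(C)C[C@@]2(CO)CC(Br)=C | intermediate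
13 | spiroketal aldehyde: as 12 with CHO (C14) in place of CH2OH | CC[C@]1(OC)CC[C@@]2(CO1)[C@H](C=C)CN(C)C[C@@]2(C=O)CC(Br)=C | intermediate
14 | acrylate aldehyde: as 13 with CH2C(=CH2)CO2Me in place of the 2-bromoallyl arm | CC[C@]1(OC)CC[C@@]2(CO1)[C@H](C=C)CN(C)C[C@@]2(C=O)CC(=C)C(=O)OC | intermediate
15 | spiro cyclopentanone: ring C closed on C22 (C14 ketone, C15H2, C16H–CO2Me, C21H2; C16 epimers) | CC[C@]1(OC)CC[C@@]2(CO1)[C@H](C=C)CN(C)C[C@@]23CC(C(=O)OC)CC3=O | intermediate
16 | ring C enol triflate: C14(OTf)=C15H, CO2Me on C16 (C16 epimers) | CC[C@]1(OC)CC[C@@]2(CO1)[C@H](C=C)CN(C)C[C@@]23CC(C(=O)OC)C=C3OS(=O)(=O)C(F)(F)F | intermediate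
17 | divinyl ketone: C14 of the ring C alkene carries the acryloyl group C13(=O)CH=CH2 (C16 epimers) | CC[C@]1(OC)CC[C@@]2(CO1)[C@H](C=C)CN(C)C[C@@]23CC(C(=O)OC)C=C3C(=O)C=C | intermediate
18 | bicyclic enone: rings C and D fused at C14=C15, C13 ketone, CO2Me on C16 (C16 epimers) | CC[C@]1(OC)CC[C@@]2(CO1)[C@H](C=C)CN(C)C[C@@]23CC(C(=O)OC)C4=C3C(=O)CC4 | intermediate
19 | dienyl triflate: TfO–C13=C14–C15=C16–CO2Me in rings C and D | CC[C@]1(OC)CC[C@@]2(CO1)[C@H](C=C)CN(C)C[C@@]23CC(C(=O)OC)=C4C3=C(OS(=O)(=O)C(F)(F)F)CC4 | intermediate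
20 | Boc-aminomethyl diene: as 19 with CH2NHBoc (C12) on C13 | CC[C@]1(OC)CC[C@@]2(CO1)[C@H](C=C)CN(C)C[C@@]23CC(C(=O)OC)=C4C3=C(CNC(=O)OC(C)(C)C)CC4 | intermediate
21 | Boc-amino aldehyde: as 20 with CHO (C11) on C10 in place of vinyl | CC[C@]1(OC)CC[C@@]2(CO1)[C@H](C=O)CN(C)C[C@@]23CC(C(=O)OC)=C4C3=C(CNC(=O)OC(C)(C)C)CC4 | intermediate
22 | amino aldehyde hemiketal: free C12 amine, C11 aldehyde, C3 hemiketal | CC[C@]1(O)CC[C@@]2(CO1)[C@H](C=O)CN(C)C[C@@]23CC(C(=O)OC)=C4C3=C(CN)CC4 | intermediate (not isolated)
23 | cyclic imine: eight-membered ring closed through C11=N–C12 | CC[C@]1(O)CC[C@@]2(CO1)[C@@H]1C=NCC3=C4C(=C(C(=O)OC)C[C@@]42CN(C)C1)CC3 | intermediate (not isolated)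
24 | azocane: aza-homologue of the target with NH between C11 and C12 | CC[C@]1(O)CC[C@@]2(CO1)[C@@H]1CNCC3=C4C(=C(C(=O)OC)C[C@@]42CN(C)C1)CC3 | intermediate
25 | isodiazene of 24 (N-amino azocanium ylide form) | CC[C@]1(O)CC[C@@]2(CO1)[C@@H]1C[N+](=[N-])CC3=C4C(=C(C(=O)OC)C[C@@]42CN(C)C1)CC3 | intermediate (not isolated)
26 | CNP0192143.3 (C3 R, C7 R, C10 S, C22 R in the SMILES numbering) | CC[C@]1(O)CC[C@@]2(CO1)[C@@H]1CCC3=C4C(=C(C(=O)OC)C[C@@]42CN(C)C1)CC3 | target

**Step count and risks**

Total step count: 19. Longest linear sequence: 19 steps (1 to 26).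

The three steps most likely to fail:

Step 19 (key step). The allylic isodiazene may shift its terminal nitrogen to C14 before N2 is lost. The radical pair may also recombine at C14 or C16 of the delocalised radical, or disproportionate by hydrogen transfer to ring-opened material. The fallback sets out from dienyl triflate 19 and returns at target 26. Stille coupling of 19 with CH2=CHSnBu3 (Pd(PPh3)4, LiCl, THF, 60 °C) would give the C13-vinyl tetraene F1. Ring-closing metathesis between the C10 and C13 vinyl groups (second-generation Grubbs catalyst, amine protonated with camphorsulfonic acid, CH2Cl2, 40 °C) would close ring B as the C11=C12 cycloheptadiene F2. Diimide (2-nitrobenzenesulfonylhydrazide, Et3N) should reduce only the disubstituted C11=C12 bond and give the methyl ketal of the target F3. Aqueous HCl in THF would then give 26.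

Step 5. The Mukaiyama–Michael addition has to join C7 to C6 next to the quaternary C22 and may stall, the vinyl ketone may polymerise under TiCl4, or the attack may take place on the wrong face. The fallback sets out from lactone 6 and returns at spiroketal alcohol 12. The same vinyl conjugate addition with a protic quench would give the saturated cis-lactone F4. Ethyl vinyl ketone 7 would be converted with HBr and ethane-1,2-diol into the bromo ketal F5 and with NaI in acetone into the iodo ketal F6. Deprotonation of F4 with LiN(i-Pr)2 and alkylation with F6 in THF/DMPU would give the alkylated lactone F7, again with C6 anti to the vinyl group. LiAlH4 would give the diol F8, and camphorsulfonic acid in CH2Cl2/MeOH would exchange the dioxolane for the cyclic methyl ketal 12.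

Step 14. The unsubstituted vinyl ketone may polymerise in acid, the oxyallyl cation may be captured by the nearby C10 vinyl group, or the ketal may be lost irreversibly. The fallback sets out from cyclopentanone 15 and returns at enone 18. Stork enamine Michael addition of 15 (pyrrolidine) to tert-butyl acrylate would give the keto diester F9 with the C27–C28–C13 chain on C15. KN(SiMe3)2 and PhNTf2 would give the tetrasubstituted enol triflate F10, and Pd(OAc)2, PPh3, HCO2H and Bu3N would reduce it to the cyclopentene F11. CF3CO2H would cleave the tert-butyl ester to the acid F12, and (CF3CO)2O followed by a methanol quench would acylate the ring C alkene at C14 and give 18.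

Further compounds
F1 | step 19 | C13-vinyl tetraene (19 with CH=CH2 in place of OTf) | CC[C@]1(OC)CC[C@@]2(CO1)[C@H](C=C)CN(C)C[C@@]23CC(C(=O)OC)=C4C3=C(C=C)CC4
F2 | step 19 | C11=C12 cycloheptadiene with ring B closed (methyl ketal) | CC[C@]1(OC)CC[C@@]2(CO1)[C@@H]1C=CC3=C4C(=C(C(=O)OC)C[C@@]42CN(C)C1)CC3
F3 | step 19 | methyl ketal of the target | CC[C@]1(OC)CC[C@@]2(CO1)[C@@H]1CCC3=C4C(=C(C(=O)OC)C[C@@]42CN(C)C1)CC3
F4 | step 5 | saturated cis-lactone with vinyl on C10 and hydrogen on C7 | CN1C[C@@H](C=C)[C@H]2C(=O)OC[C@]2(C1)CC(Br)=C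
F5 | step 5 | 2-(2-bromoethyl)-2-ethyl-1,3-dioxolane | CCC1(CCBr)OCCO1
F6 | step 5 | 2-ethyl-2-(2-iodoethyl)-1,3-dioxolane | CCC1(CCI)OCCO1
F7 | step 5 | alkylated lactone with the dioxolane-protected 3-oxopentyl chain on C7 | CCC1(OCCO1)CC[C@]12C(=O)OC[C@@]1(CC(Br)=C)CN(C)C[C@H]2C=C
F8 | step 5 | C8/C14 diol with the dioxolane-protected chain | CCC1(OCCO1)CC[C@@]1(CO)[C@H](C=C)CN(C)C[C@@]1(CO)CC(Br)=C
F9 | step 14 | keto diester: 15 with CH2CH2CO2t-Bu on C15 | CC[C@]1(OC)CC[C@@]2(CO1)[C@H](C=C)CN(C)C[C@@]23CC(C(=O)OC)C(CCC(=O)OC(C)(C)C)C3=O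
F10 | step 14 | tetrasubstituted enol triflate C14(OTf)=C15 | CC[C@]1(OC)CC[C@@]2(CO1)[C@H](C=C)CN(C)C[C@@]23CC(C(=O)OC)C(CCC(=O)OC(C)(C)C)=C3OS(=O)(=O)C(F)(F)F
F11 | step 14 | cyclopentene C14H=C15 with the tert-butyl propanoate chain | CC[C@]1(OC)CC[C@@]2(CO1)[C@H](C=C)CN(C)C[C@@]23CC(C(=O)OC)C(CCC(=O)OC(C)(C)C)=C3
F12 | step 14 | cyclopentene propanoic acid | CC[C@]1(OC)CC[C@@]2(CO1)[C@H](C=C)CN(C)C[C@@]23CC(C(=O)OC)C(CCC(=O)O)=C3
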